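The earlier runs and the new flask were generated by integration from invented constants, and the scatter is random.

The ratio of incoming ligand to starting complex is the first thing to read from a charge: each exchange spends one incoming ligand on one complex, so turnovers can be counted before any rate is known.

in all of them: starting complex 0.077 M; protic impurity 0.0231 M
- ash: incoming ligand 0.025 M; leaving ligand 0.077 M; run made earlier
- cedar: incoming ligand 0.057 M; leaving ligand 0.077 M; run made earlier
- flask: incoming ligand 0.0380 M; leaving ligand 0.0770 M; time 8.0 d

| run | time / d | complex with one exchanged / % | starting complex / % |
|---|---|---|---|
| ash | 0.625 | 13.2 | 56.9 |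
| ash | 1.67 | 23.4 | 46.2 |
| ash | 3.00 | 28.7 | 41.4 |
| ash | 8.00 | 31.5 | 38.3 |
| cedar | 0.625 | 24.1 | 45.0 |
| cedar | 1.67 | 40.0 | 28.3 |
| cedar | 3.00 | 47.9 | 19.0 |
| cedar | 8.00 | 54.1 | 10.4 |

(each reading ± 0.3 percentage points)

- equivalents of incoming ligand to starting complex, everything else as given, that leave most complex with one exchanged at 8.0 d
- the amount of complex with one exchanged then, in percent of the starting complex charged
- the amount of complex with one exchanged with the amounts as given



With the main step alone, the flask holds incoming ligand for [incoming ligand]/[starting complex] = 49.4% of its complex. Adding the impurity changes the supply of complex. The two species read in the ash run sum to 70.1% at 0.625 d, and [protic impurity]/[starting complex] is 30.0%, so the readings look like one complex lost per impurity, early. The surviving complex in the flask is still more than the incoming ligand, which makes the ligand the limiting reagent there and leaves the count unchanged. The smaller of [incoming ligand] and [starting complex] − [protic impurity], divided by [starting complex], gives 49.4%, the ligand budget.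

The remaining processes show up as a shortfall against that budget. The ash run has a budget of 32.5% and reads 31.5% at 8.00 d, a share of 97.0%. The cedar run has 70.0% and reads 54.1%, a share of 77.3%; its sum sinks to 64.5%, which suggests a second exchange. Interpolating on [incoming ligand] gives the flask an estimated share of 89.0%, hence an estimate of 43.9% of complex with one exchanged. The cedar run, at 0.740 equiv, still reads 10.4% of starting complex, so this reckoning puts the peak above that charge and above that run's reading of 54.1%.

The forecast, lower than this reckoning for the flask, gives 42%, with a peak of 54.4% near 0.8 equiv, “as double exchange offsets the remaining starting complex”.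

The flask gives 44.1%, and the best charge, 0.844 equiv, gives 54.8%.

    complex with one exchanged + incoming ligand ⇌ leaving ligand + complex with two exchanged (K = 36.0, k = 0.0500 M⁻¹ h⁻¹)
    starting complex + incoming ligand ⇌ leaving ligand + complex with one exchanged (K = 0.330, k = 1.50 M⁻¹ h⁻¹)
    leaving ligand → by-product carried off (k = 0.160 h⁻¹)
    protic impurity + starting complex → quenched substrate (k = 160 M⁻¹ h⁻¹)

At 8.00 d the flask holds 1.98% of complex with two exchanged, each carrying two incoming ligands. Counting these twice, adding 44.1% and the free ligand, 1.29% of the complex charged, returns 49.4%, the ligand budget.

A neighbour charged with 0.31 M of starting complex has a budget of 12.3%. That neighbour gives 12.0% of complex with one exchanged.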